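**Retrosynthetic overview**
1. Target 28 ← 26 by Saegusa–Ito dehydrogenation at C2–C3. 26 ← carbonate 25 by transannular allylic etherification with zerovalent palladium: C5 (allylic to the C4=C15 methylidene) and the tertiary oxygen on C10 face each other across the ten-membered carbocycle C1–C10, and the C5–O bond divides that ring into the two seven-membered oxacycles O–C5–C4–C3–C2–C1–C10 and O–C5–C6–C7–C8–C9–C10.
2. 25 ← seco aldehyde 23 by Ni/Cr closure of C4–C5 (alkenyl iodide onto aldehyde), with the lactone and the C8 angelate already in place.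
3. 23 ← aldehyde 12 + allyl bromide 16 by indium Barbier union at C7–C8 (sets C7 and C8), angeloylation of O8, then lactone closure from O6.
4. 12 ← (S)-citramalic acid (C8–C10, C14, C1; C10 stereocentre) + MeMgBr (C2) + 2-iodoallyl bromide 3 (C3, C4, C15). 16 ← (R)-glyceraldehyde acetonide (C5–C7; C6 stereocentre) + methyl acrylate (C11–C13).
5. Ring order: γ-lactone (step 14), ten-membered carbocycle (step 16), both oxepane rings by one bond (step 18).

Key step: step 18

Remark: germacrane numbering (C1 ketone, C4=C15, C5, C6 lactone O–CH, C7, C8 angelate CH, C10 quaternary, C11=C13, C12 lactone C=O) is used for all intermediates; the Ni/Cr closure is not expected to control C5, so 24 and 25 are drawn as the (5S) epimers and carried on with their C5 epimers, which should converge in step 18.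

**Route**

Step 1
Reactants: 1 prop-2-yn-1-ol
Product: 2 2-iodoprop-2-en-1-ol
Conditions: NaI, TMSCl, H2O, MeCN, rt
Reagents that add atoms: sodium iodide [Na+].[I-]
Why: Markovnikov hydroiodination of the terminal alkyne by HI made in situ (alkyne hydrohalogenation) should place iodine on the internal carbon.

Step 2
Reactants: 2 2-iodoprop-2-en-1-ol
Product: 3 3-bromo-2-iodoprop-1-ene
Conditions: PBr3, pyridine (cat.), Et2O, 0 °C
Reagents that add atoms: phosphorus tribromide BrP(Br)Br
Why: Bromination of a primary allylic alcohol with PBr3 (nucleophilic substitution) should proceed without touching the alkenyl iodide.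

Step 3
Reactants: 4 (S)-citramalic acid
Product: 5 2-[(4S)-2,2,4-trimethyl-5-oxo-1,3-dioxolan-4-yl]acetic acid
Conditions: 2,2-dimethoxypropane, TsOH·H2O (cat.), rt
Reagents that add atoms: 2,2-dimethoxypropane COC(C)(C)OC
Why: Acid-catalysed dioxolanone (acetonide) formation ties up the tertiary hydroxyl and the adjacent carboxyl (future C1), leaving the C8 acid free and C10 untouched.

Step 4
Reactants: 5 2-[(4S)-2,2,4-trimethyl-5-oxo-1,3-dioxolan-4-yl]acetic acid
Product: 7 (3S)-3-hydroxy-3-methyloxolan-2-one, via hydroxyethyl dioxolanone 6 (not isolated)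
Conditions: BH3·SMe2, THF, 0 °C to rt; MeOH quench; then TsOH·H2O (cat.), CH2Cl2, rt
Reagents that add atoms: none
Why: Chemoselective borane reduction of the free acid beside the dioxolanone, then acid-catalysed translactonisation of the γ-hydroxy dioxolanone to the five-membered lactone with loss of acetone; C10 is not involved.

Step 5
Reactants: 7 (3S)-3-hydroxy-3-methyloxolan-2-one
Product: 8 (2S)-2,4-dihydroxy-N-methoxy-N,2-dimethylbutanamide
Conditions: MeNH(OMe)·HCl, AlMe3, CH2Cl2, 0 °C to rt
Reagents that add atoms: N,O-dimethylhydroxylamine hydrochloride CNOC.Cl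
Why: Aminolysis of the lactone by the aluminium amide of N,O-dimethylhydroxylamine (Weinreb amide formation) should open the ring at C1.

Step 6
Reactants: 8 (2S)-2,4-dihydroxy-N-methoxy-N,2-dimethylbutanamide
Product: 9 (2S)-N-methoxy-N,2-dimethyl-2,4-bis(triethylsilyloxy)butanamide
Conditions: TESOTf, 2,6-lutidine, CH2Cl2, −78 to 0 °C
Reagents that add atoms: triethylsilyl trifluoromethanesulfonate CC[Si](CC)(CC)OS(=O)(=O)C(F)(F)F
Why: Silyl triflate silylation should protect both the primary (C8) and the tertiary (C10) hydroxyl.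

Step 7
Reactants: 9 (2S)-N-methoxy-N,2-dimethyl-2,4-bis(triethylsilyloxy)butanamide
Product: 10 (3S)-3-methyl-3,5-bis(triethylsilyloxy)pentan-2-one
Conditions: MeMgBr, THF, 0 °C
Reagents that add atoms: methylmagnesium bromide C[Mg]Br
Why: Weinreb ketone synthesis, in which the chelated tetrahedral intermediate prevents over-addition and delivers the C1 methyl ketone (methyl = C2).

Step 8
Reactants: 10 (3S)-3-methyl-3,5-bis(triethylsilyloxy)pentan-2-one; 3 3-bromo-2-iodoprop-1-ene
Product: 11 (6S)-2-iodo-6-methyl-6,8-bis(triethylsilyloxy)oct-1-en-5-one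
Conditions: LiN(iPr)2 (LDA), THF, −78 °C; then 3, DMPU, −78 to −30 °C
Reagents that add atoms: none
Why: Kinetic lithium enolate alkylation, in which only the C2 methyl can enolise because C10 is quaternary and the allylic bromide is displaced while the alkenyl iodide stays intact.

Step 9
Reactants: 11 (6S)-2-iodo-6-methyl-6,8-bis(triethylsilyloxy)oct-1-en-5-one
Product: 12 (3S)-7-iodo-3-methyl-4-oxo-3-(triethylsilyloxy)oct-7-enal
Conditions: (COCl)2, DMSO, CH2Cl2, −78 to −40 °C; then Et3N
Reagents that add atoms: none
Why: Swern oxidation cleaves and oxidises the primary triethylsilyl ether directly to the C8 aldehyde while the tertiary silyl ether should survive.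

Step 10
Reactants: 13 (4R)-2,2-dimethyl-1,3-dioxolane-4-carbaldehyde; 14 methyl acrylate
Product: 15 methyl 2-{[(4R)-2,2-dimethyl-1,3-dioxolan-4-yl](hydroxy)methyl}prop-2-enoate (both carbinol epimers)
Conditions: DABCO (0.5 equiv), dioxane/H2O, rt
Reagents that add atoms: none
Why: Morita–Baylis–Hillman reaction; the carbinol centre is of no consequence because step 11 removes it, and the dioxolane centre (future C6) comes from the aldehyde.

Step 11
Reactants: 15 methyl 2-{[(4R)-2,2-dimethyl-1,3-dioxolan-4-yl](hydroxy)methyl}prop-2-enoate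
Product: 16 methyl (2Z)-2-(bromomethyl)-3-[(4S)-2,2-dimethyl-1,3-dioxolan-4-yl]prop-2-enoate
Conditions: NBS, Me2S, CH2Cl2, 0 °C to rt
Reagents that add atoms: N-bromosuccinimide O=C1CCC(=O)N1Br
Why: Corey–Kim-type activation of the allylic alcohol and SN2′ entry of bromide (allylic transposition) should give the (Z)-2-(bromomethyl)enoate under neutral conditions that spare the acetonide.

Step 12
Reactants: 12 (3S)-7-iodo-3-methyl-4-oxo-3-(triethylsilyloxy)oct-7-enal; 16 methyl (2Z)-2-(bromomethyl)-3-[(4S)-2,2-dimethyl-1,3-dioxolan-4-yl]prop-2-enoate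
Product: 17 methyl (3R,4R,6S)-3-[(4S)-2,2-dimethyl-1,3-dioxolan-4-yl]-4-hydroxy-10-iodo-6-methyl-2-methylidene-7-oxo-6-(triethylsilyloxy)undec-10-enoate
Conditions: In powder, THF, rt, ultrasound
Reagents that add atoms: none
Why: Indium Barbier allylation through a chair transition state, in which the Z geometry (C6 cis to the indium-bearing C13) gives the syn relation of the C6 branch and O8, and coordination of the dioxolane O6 to indium turns C5 to one face of C7=C11 so that the aldehyde enters on the other, setting C7 (R) and C8 (R) while ketone and alkenyl iodide are left alone.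

Step 13
Reactants: 17 methyl (3R,4R,6S)-3-[(4S)-2,2-dimethyl-1,3-dioxolan-4-yl]-4-hydroxy-10-iodo-6-methyl-2-methylidene-7-oxo-6-(triethylsilyloxy)undec-10-enoate; 18 angelic acid
Product: 20 C8 angelate of 17, via mixed anhydride 19 (not isolated)
Conditions: 18, 2,4,6-trichlorobenzoyl chloride, Et3N, PhMe, rt; then 17, PhMe, 75 °C (no DMAP)
Reagents that add atoms: none
Why: Yamaguchi-type esterification through the preformed mixed anhydride without nucleophilic catalyst should keep the Z geometry of the angelate and, by capping O8, prevents lactonisation towards C8.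

Step 14
Reactants: 20 C8 angelate of 17
Product: 22 (6S,7R,8R,10S)-8-angeloyloxy-5,10-dihydroxy-4-iodo-1-oxo-4,5-secogermacra-4(15),11(13)-dien-12,6-olide, via triol ester 21 (not isolated)
Conditions: TsOH·H2O (cat.), MeOH, rt
Reagents that add atoms: none
Why: Acid-catalysed removal of the acetonide and the tertiary silyl ether, then lactonisation of the C6 hydroxyl onto the acrylate ester, the five-membered lactone being favoured over the six-membered one through O5 under equilibrating conditions and the C6/C7 trans relation being already fixed.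

Step 15
Reactants: 22 (6S,7R,8R,10S)-8-angeloyloxy-5,10-dihydroxy-4-iodo-1-oxo-4,5-secogermacra-4(15),11(13)-dien-12,6-olide
Product: 23 the C5 aldehyde of 22
Conditions: Dess–Martin periodinane, NaHCO3, CH2Cl2, 0 °C to rt; used crude
Reagents that add atoms: none
Why: Dess–Martin oxidation of the primary C5 alcohol under buffered conditions should spare the tertiary alcohol and limit epimerisation at C6.

Step 16
Reactants: 23 the C5 aldehyde of 22
Product: 24 (5S,6S,7R,8R,10S)-8-angeloyloxy-5,10-dihydroxy-1-oxogermacra-4(15),11(13)-dien-12,6-olide (5S epimer drawn, 5-epimer expected alongside)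
Conditions: CrCl2 (excess), NiCl2 (cat.), DMSO/THF, 0.003 M, rt, slow addition of 23
Reagents that add atoms: none
Why: Nozaki–Hiyama–Kishi reaction, in which the nickel-catalysed C4 alkenylchromium species adds to the C5 aldehyde at high dilution to close the ten-membered carbocycle, the aldehyde reacting in preference to the hindered C1 ketone and the C5 configuration not being relied on.

Step 17
Reactants: 24 (5S,6S,7R,8R,10S)-8-angeloyloxy-5,10-dihydroxy-1-oxogermacra-4(15),11(13)-dien-12,6-olide
Product: 25 5-O-methoxycarbonyl derivative of 24 (C5 methyl carbonate, C10 hydroxyl free)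
Conditions: ClCO2Me, pyridine, CH2Cl2, 0 °C
Reagents that add atoms: methyl chloroformate COC(=O)Cl
Why: Acylation of the secondary allylic alcohol with a chloroformate, the tertiary C10 hydroxyl being too hindered to react.

Step 18
Reactants: 25 5-O-methoxycarbonyl derivative of 24
Product: 26 (5S,6S,7R,8R,10S)-8-angeloyloxy-5,10-epoxy-1-oxogermacra-4(15),11(13)-dien-12,6-olide (2,3-dihydro target)
Conditions: Pd2(dba)3·CHCl3 (5 mol %), PPh3 (25 mol %), THF, 0.005 M, rt to 45 °C
Reagents that add atoms: none
Why: Proposed new method: zerovalent palladium should ionise the C5 carbonate with inversion to the 2-substituted allyl complex over C15–C4–C5, CO2 is lost, and the methoxide so formed deprotonates the tertiary α-ketol hydroxyl at C10, whose alkoxide attacks C5 on the face away from palladium and restores the C4=C15 methylidene. The closest known reaction is the intramolecular Tsuji–Trost O-allylation of hydroxy allylic carbonates; its transannular use across a ten-membered carbocycle is the untested part. The one C5–O bond closes both oxepane rings: the ring O–C5–C6–C7–C8–C9–C10 by an exo attack on the allyl terminus (allyl unit outside the ring) and the ring O–C5–C4–C3–C2–C1–C10 by a closure that keeps C4 in the ring and C15 exocyclic. The new C5 stereocentre is controlled by the fixed C10 centre, since an oxygen bridge across the ring can only be cis: (5S)-25 reacts with net retention by double inversion, and the (5R) epimer should converge because the allyl complex can change palladium face through its C15-bound sigma form. The selectivity needed is attack at C5 and not at C15, which would also close a seven-membered ring through C1–C3 but leaves a nine-membered ring with a bridgehead C4=C5 alkene; it rests on geometry, C5 lying within transannular reach of O10 on both tethers while C15 projects out of the macrocycle. O-allylation over methoxide capture should be favoured by the acidity of the α-ketol hydroxyl and by high dilution, and the α-methylidene lactone, angelate and ketone should not be touched by the soft palladium manifold.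

Step 19
Reactants: 26 (5S,6S,7R,8R,10S)-8-angeloyloxy-5,10-epoxy-1-oxogermacra-4(15),11(13)-dien-12,6-olide
Product: 27 C1–C2 trimethylsilyl enol ether of 26
Conditions: TMSOTf, Et3N, CH2Cl2, 0 °C
Reagents that add atoms: trimethylsilyl trifluoromethanesulfonate C[Si](C)(C)OS(=O)(=O)C(F)(F)F
Why: Soft enolisation with silyl triflate and amine, regiospecific because C10 is quaternary and only C2 carries enolisable hydrogens.

Step 20
Reactants: 27 C1–C2 trimethylsilyl enol ether of 26
Product: 28 (5S,6S,7R,8R,10S)-8-angeloyloxy-5,10-epoxy-1-oxogermacra-2,4(15),11(13)-trien-12,6-olide (target)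
Conditions: Pd(OAc)2 (1.2 equiv), MeCN, rt
Reagents that add atoms: none
Why: Saegusa–Ito oxidation, in which the C2 palladium enolate loses a β-hydride from C3 to give the C2–C3 enone, necessarily cis within the seven-membered ring.

**Compound list**
1 | prop-2-yn-1-ol | C#CCO | starting material
2 | 2-iodoprop-2-en-1-ol | C=C(I)CO | intermediate
3 | 3-bromo-2-iodoprop-1-ene | C=C(I)CBr | intermediate
4 | (S)-citramalic acid, (2S)-2-hydroxy-2-methylbutanedioic acid | OC(=O)C[C@](C)(O)C(=O)O | starting material
5 | 2-[(4S)-2,2,4-trimethyl-5-oxo-1,3-dioxolan-4-yl]acetic acid | OC(=O)C[C@]1(C)OC(C)(C)OC1=O | intermediate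
6 | (5S)-5-(2-hydroxyethyl)-2,2,5-trimethyl-1,3-dioxolan-4-one (not isolated) | OCC[C@]1(C)OC(C)(C)OC1=O | intermediate
7 | (3S)-3-hydroxy-3-methyloxolan-2-one | C[C@]1(O)CCOC1=O | intermediate
8 | (2S)-2,4-dihydroxy-N-methoxy-N,2-dimethylbutanamide | CON(C)C(=O)[C@@](C)(O)CCO | intermediate
9 | (2S)-N-methoxy-N,2-dimethyl-2,4-bis(triethylsilyloxy)butanamide | CON(C)C(=O)[C@@](C)(O[Si](CC)(CC)CC)CCO[Si](CC)(CC)CC | intermediate
10 | (3S)-3-methyl-3,5-bis(triethylsilyloxy)pentan-2-one | CC(=O)[C@@](C)(O[Si](CC)(CC)CC)CCO[Si](CC)(CC)CC | intermediate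
11 | (6S)-2-iodo-6-methyl-6,8-bis(triethylsilyloxy)oct-1-en-5-one | C=C(I)CCC(=O)[C@@](C)(O[Si](CC)(CC)CC)CCO[Si](CC)(CC)CC | intermediate
12 | (3S)-7-iodo-3-methyl-4-oxo-3-(triethylsilyloxy)oct-7-enal | C=C(I)CCC(=O)[C@@](C)(O[Si](CC)(CC)CC)CC=O | intermediate
13 | (4R)-2,2-dimethyl-1,3-dioxolane-4-carbaldehyde, (R)-glyceraldehyde acetonide | O=C[C@H]1COC(C)(C)O1 | starting material
14 | methyl acrylate | C=CC(=O)OC | starting material
15 | methyl 2-{[(4R)-2,2-dimethyl-1,3-dioxolan-4-yl](hydroxy)methyl}prop-2-enoate, both carbinol epimers | C=C(C(=O)OC)C(O)[C@H]1COC(C)(C)O1 | intermediate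
16 | methyl (2Z)-2-(bromomethyl)-3-[(4S)-2,2-dimethyl-1,3-dioxolan-4-yl]prop-2-enoate | COC(=O)/C(CBr)=C/[C@H]1COC(C)(C)O1 | intermediate
17 | methyl (3R,4R,6S)-3-[(4S)-2,2-dimethyl-1,3-dioxolan-4-yl]-4-hydroxy-10-iodo-6-methyl-2-methylidene-7-oxo-6-(triethylsilyloxy)undec-10-enoate | C=C(C(=O)OC)[C@@H]([C@H]1COC(C)(C)O1)[C@H](O)C[C@](C)(O[Si](CC)(CC)CC)C(=O)CCC(I)=C | intermediate
18 | angelic acid, (2Z)-2-methylbut-2-enoic acid | C/C=C(/C)C(=O)O | starting material
19 | (2Z)-2-methylbut-2-enoic 2,4,6-trichlorobenzoic anhydride (not isolated) | C/C=C(/C)C(=O)OC(=O)c1c(Cl)cc(Cl)cc1Cl | intermediate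
20 | C8 angelate of 17 (4-O-[(2Z)-2-methylbut-2-enoyl] ester; acetonide, silyl ether, methyl ester, ketone and alkenyl iodide unchanged) | C=C(C(=O)OC)[C@@H]([C@H]1COC(C)(C)O1)[C@H](OC(=O)/C(C)=C\C)C[C@](C)(O[Si](CC)(CC)CC)C(=O)CCC(I)=C | intermediate
21 | triol methyl ester: 20 without acetonide and silyl group, C5, C6 and C10 hydroxyls free (not isolated) | C=C(C(=O)OC)[C@@H]([C@H](O)CO)[C@H](OC(=O)/C(C)=C\C)C[C@](C)(O)C(=O)CCC(I)=C | intermediate
22 | (6S,7R,8R,10S)-8-angeloyloxy-5,10-dihydroxy-4-iodo-1-oxo-4,5-secogermacra-4(15),11(13)-dien-12,6-olide | C=C1C(=O)O[C@H](CO)[C@H]1[C@H](OC(=O)/C(C)=C\C)C[C@](C)(O)C(=O)CCC(I)=C | intermediate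
23 | C5 aldehyde of 22: (6S,7R,8R,10S)-8-angeloyloxy-10-hydroxy-4-iodo-1,5-dioxo-4,5-secogermacra-4(15),11(13)-dien-12,6-olide | C=C1C(=O)O[C@H](C=O)[C@H]1[C@H](OC(=O)/C(C)=C\C)C[C@](C)(O)C(=O)CCC(I)=C | intermediate
24 | (5S,6S,7R,8R,10S)-8-angeloyloxy-5,10-dihydroxy-1-oxogermacra-4(15),11(13)-dien-12,6-olide (5S epimer drawn) | C=C1C(=O)O[C@H]2[C@H]1[C@H](OC(=O)/C(C)=C\C)C[C@](C)(O)C(=O)CCC(=C)[C@@H]2O | intermediate
25 | 5-O-methoxycarbonyl derivative of 24 (key-step precursor) | C=C1C(=O)O[C@H]2[C@H]1[C@H](OC(=O)/C(C)=C\C)C[C@](C)(O)C(=O)CCC(=C)[C@@H]2OC(=O)OC | intermediate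
26 | (5S,6S,7R,8R,10S)-8-angeloyloxy-5,10-epoxy-1-oxogermacra-4(15),11(13)-dien-12,6-olide | C=C1C(=O)O[C@H]2[C@H]1[C@H](OC(=O)/C(C)=C\C)C[C@]1(C)O[C@H]2C(=C)CCC1=O | intermediate
27 | C1–C2 trimethylsilyl enol ether of 26 | C=C1C(=O)O[C@H]2[C@H]1[C@H](OC(=O)/C(C)=C\C)C[C@]1(C)O[C@H]2C(=C)CC=C1O[Si](C)(C)C | intermediate
28 | (5S,6S,7R,8R,10S)-8-angeloyloxy-5,10-epoxy-1-oxogermacra-2,4(15),11(13)-trien-12,6-olide | C=C1C(=O)O[C@H]2[C@H]1[C@H](OC(=O)/C(C)=C\C)C[C@]1(C)O[C@H]2C(=C)C=CC1=O | target

**Step count**
Total: 20 steps. Longest linear sequence: 16 steps (steps 3–9 and 12–20, from 4).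

**Steps most likely to fail**

1. Step 18 (transannular etherification). The allyl complex may be captured at C15 or by methoxide instead of by O10. The alkoxide may add to the α-methylidene lactone or set off an α-ketol shift. Ionisation of the hindered ring carbonate may be slow. Fallback with known chemistry, setting out from 24 and returning at 26: Dess–Martin oxidation of the C5 hydroxyl gives the C10-hydroxy 4(15)-en-5-one F1. With TMSOTf this should close across the ring through O10 to the bridged hemiketal F2. Et3SiH then reduces the derived oxocarbenium ion (reductive etherification of a hydroxy ketone, the usual way to oxepanes) to 26. The C5 configuration is again forced by the bridge.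

2. Step 16 (ten-membered closure). Oligomerisation may outrun the strained medium-ring closure, and the α-acyloxy aldehyde may epimerise at C6 or decompose before it is trapped. Fallback, setting out from 10 and returning at 24, replaces the alkenyl halide addition by a nickel-catalysed reductive alkyne–aldehyde cyclisation. Alkylation of the enolate of 10 with propargyl bromide gives the alkynyl ketone F4. Swern oxidation as in step 9 gives the aldehyde F5. Indium allylation with 16 as in step 12 gives the adduct F6, and angeloylation as in step 13 gives the angelate F7. Acid as in step 14 passes through the triol ester F8 to the hydroxymethyl lactone F9, and Dess–Martin oxidation gives the ynal F10. Ni(cod)2 with a bulky N-heterocyclic carbene (SIPr) and Et3SiH should join the internal alkyne carbon C4 to C5 and give the exocyclic allylic silyl ether F11. HF·pyridine then frees 24.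

3. Step 12 (fragment union). Facial selection at C7 may not follow the indium chelate, so that the aldehyde enters on the other face and C7 and C8 both come out inverted; the C8 hydroxyl may also close onto the ester before it is acylated. Fallback, setting out from 16 and returning at 17: Pd2(dba)3-catalysed borylation with bis(pinacolato)diboron gives the allylboronate F3, with CH2B cis to the dioxolane. Its allylboration of 12 is run under a chiral BINOL-derived phosphoric acid (TRIP). The aldehyde face, and through the closed chair C7 as well, is then chosen by the catalyst and not by the dioxolane. Hydrolytic work-up of the borate gives 17.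

**Further compounds**
F1 | step 18 | (6S,7R,8R,10S)-8-angeloyloxy-10-hydroxy-1,5-dioxogermacra-4(15),11(13)-dien-12,6-olide | C=C1C(=O)O[C@H]2[C@H]1[C@H](OC(=O)/C(C)=C\C)C[C@](C)(O)C(=O)CCC(=C)C2=O
F2 | step 18 | 5-hydroxy derivative of 26 (transannular C5,C10 hemiketal of F1) | C=C1C(=O)O[C@H]2[C@H]1[C@H](OC(=O)/C(C)=C\C)C[C@]1(C)O[C@@]2(O)C(=C)CCC1=O
F3 | step 12 | methyl 3-[(4S)-2,2-dimethyl-1,3-dioxolan-4-yl]-2-[(4,4,5,5-tetramethyl-1,3,2-dioxaborolan-2-yl)methyl]prop-2-enoate, CH2B cis to the dioxolane (2E by the sequence rule) | COC(=O)/C(CB1OC(C)(C)C(C)(C)O1)=C/[C@H]2COC(C)(C)O2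
F4 | step 16 | (6S)-6-methyl-6,8-bis(triethylsilyloxy)oct-1-yn-5-one | C#CCCC(=O)[C@@](C)(O[Si](CC)(CC)CC)CCO[Si](CC)(CC)CC
F5 | step 16 | (3S)-3-methyl-4-oxo-3-(triethylsilyloxy)oct-7-ynal | C#CCCC(=O)[C@@](C)(O[Si](CC)(CC)CC)CC=O
F6 | step 16 | alkyne analogue of 17 (terminal C4≡C15 in place of the iodoalkene) | C=C(C(=O)OC)[C@@H]([C@H]1COC(C)(C)O1)[C@H](O)C[C@](C)(O[Si](CC)(CC)CC)C(=O)CCC#C
F7 | step 16 | alkyne analogue of 20 | C=C(C(=O)OC)[C@@H]([C@H]1COC(C)(C)O1)[C@H](OC(=O)/C(C)=C\C)C[C@](C)(O[Si](CC)(CC)CC)C(=O)CCC#C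
F8 | step 16 | alkyne analogue of 21 (not isolated) | C=C(C(=O)OC)[C@@H]([C@H](O)CO)[C@H](OC(=O)/C(C)=C\C)C[C@](C)(O)C(=O)CCC#C
F9 | step 16 | alkyne analogue of 22 | C=C1C(=O)O[C@H](CO)[C@H]1[C@H](OC(=O)/C(C)=C\C)C[C@](C)(O)C(=O)CCC#C
F10 | step 16 | alkyne analogue of 23 (ynal) | C=C1C(=O)O[C@H](C=O)[C@H]1[C@H](OC(=O)/C(C)=C\C)C[C@](C)(O)C(=O)CCC#C
F11 | step 16 | 5-O-triethylsilyl ether of 24 | C=C1C(=O)O[C@H]2[C@H]1[C@H](OC(=O)/C(C)=C\C)C[C@](C)(O)C(=O)CCC(=C)[C@@H]2O[Si](CC)(CC)CC
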